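The data were generated by integration for an exercise.

This flask is charged with less E than X, 0.95 equiv, so E is the limiting reagent.

in all of them: X 1.5 M
- noon: E 0.95 equiv; the very flask that is asked about, followed so far
- flask: E 0.950 equiv; time 30 h

noon run (percent of the X charged)

| time / h | J / % | L / % | X / % | G / % | Z / % | D / % |
|---|---|---|---|---|---|---|
| 1.33 | 6.4 | 0.2 | 87.4 | 7.6 | 0 | 0 |
| 2.50 | 5.9 | 1.5 | 79.9 | 10.3 | 0.8 | 0.5 |
| 4.00 | 12.2 | 0 | 72.9 | 15.1 | 0 | 0 |
| 5.00 | 15.1 | 1.5 | 69.6 | 16.5 | 0 | 0 |

(standard deviation of a reading: 1 percentage point)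

- the species that holds most of what was charged as X, at 30 h (D / X / Z / J / G / L)
- the largest share itself, whichever of these holds it, in percent of the X charged

- the numbers in the tables scatter with a standard deviation of 1 percentage point
- a reading or a percentage of D is of its free form alone

Two chemists read this noon run. The first sees X slowing and takes the middle of two extrapolations. The forecast is that side's: X leads with 42%. Its words: “I expect X still holds the largest share”.

The second writes the balance of E, taking G to hold one E and J none, and counting L, Z and D, near the scatter, as nothing. Define the free pool P as the percent of the X charged not tied to E, which is 83.5% at 5.00 h. The readings of X plus J give 84.7%, 1.2 percentage points away, against a scatter of 1 point per reading. By this reckoning E stands at 82.6% of its charge.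

The second chemist takes X to turn to J inside the pool. Read as first order, the last reading gives 0.0393 h⁻¹. By this estimate J passes X at 17.7 h. So the second chemist commits to J, with 57.8% if the pool stays at its last value.

This flask gives J at 44.0%, and X at 31.5%, at 30 h.

    X ⇌ J (K = 8.10, k = 9.90 × 10⁻⁶ s⁻¹)
    E + J → Z (k = 2.20 × 10⁻⁶ M⁻¹ s⁻¹)
    X + E ⇌ G (K = 0.320 M⁻¹, k = 1.30 × 10⁻⁵ M⁻¹ s⁻¹)
    Z → D (k = 7.60 × 10⁻⁶ s⁻¹)
    E + D ⇌ Q (K = 0.350 M⁻¹, k = 6.00 × 10⁻⁶ M⁻¹ s⁻¹)
    G → L (k = 3.40 × 10⁻⁶ s⁻¹)

Q holds two E, so the E left, 73.9% of its charge, gives this flask a pool of 75.5%, less than the 83.5% read at 5.00 h, and X plus J stand at 75.5%. The neighbour flask, the same charge read at 20.0 h, has a pool of 77.0%, and there the forecast's X leads, 40.6% against 36.5% of J, so the crossing came later than the reckoned 17.7 h. At 3.00 h in this flask, with X at 77.7%, the step X + E ⇌ G had carried G to 12.7%, ahead of J at 9.16%. From 15.0 h to 30 h, as X fell from 46.7% to 31.5%, G fell from 17.2% to 11.8% and J rose from 30.9% to 44.0%.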